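Labels: ring A = enolised trione ring, ring B = spiro cyclohexane, ring C = cyclopentane. Retrosynthetic cuts, in order: the prenyl–C bond at the C(CH3)(prenyl) carbon of ring A; the acyl–ring A bond; the spiro C–CH2 bond next to the ring B C(CH3)(OH); the spiro C–CH2 bond on the ring-fusion CH. This leaves 2-methylphloroglucinol, (S)-2-methylbutanoic acid and a C10 cyclopentane.
Enabling feature: in ring C the carbinol carbon C(CH3)(OH) and the two ring-fusion CH groups are contiguous, and the CH next to the carbinol carries the ring B CH2 as its only exocyclic carbon. Ring C plus this CH2 is the carbon ring of carvone (C2, C3, C4, C5, C6 plus C1), and the other ring-fusion CH (carvone C5) already bears the three remaining ring B carbons as isopropenyl.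
Ring C is therefore contracted rather than closed: a Wolff 1,2-shift moves the oxygenated C2 from the carbonyl carbon C1 to C6 and pushes C1 out of the six-membered ring as a ketene carbon.
Forward order: oxygenated carvone ring; ring C together with a temporary γ-lactone in one flask; union with the arene through the extruded carbon; ring B by dearomatising closure at the spiro carbon; acyl group; prenyl group.
Stereochemistry: one ring-fusion CH comes from (S)-carvone; the ring C carbinol from axial O2 capture; the second ring-fusion CH from kinetic protonation after the shift; the ring B carbinol from A1,3-controlled iodolactonisation; the spiro carbon from a bulky OTIPS helper on the arene; C(CH3)(prenyl) from a chiral palladium catalyst; the side chain from the chiral acid.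

Key step: step 4

Assumption: ring A compounds are written as one representative enol tautomer, and the DACH-phenyl Trost ligand is used as whichever antipode builds the (R)-configured C(CH3)(prenyl) centre (both antipodes are commercial).

Step 1
Reactants: 1 (S)-(+)-carvone
Product: 3 (2R,5S)-2-hydroxy-2-methyl-5-(prop-1-en-2-yl)cyclohexan-1-one, via α-hydroperoxy ketone 2 (not isolated)
Conditions: Mn(dpm)3 (dpm = dipivaloylmethanate, 3 mol %), PhSiH3, O2 (1 atm), iPrOH, 0 °C; then P(OEt)3
Reagents that add atoms: dioxygen O=O
Why: Mukaiyama-type reductive α-hydroxylation of an enone, in which hydrogen delivery to the β-carbon gives the α-carbonyl radical/enolate that should take up O2 along the axial trajectory of the chair with equatorial isopropenyl (the sense known for axial alkylation of dihydrocarvone enolates), so the new C–O bond is cis to isopropenyl, while the isolated alkene reacts more slowly than the enone at 0 °C.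

Step 2
Reactants: 3 (2R,5S)-2-hydroxy-2-methyl-5-(prop-1-en-2-yl)cyclohexan-1-one
Product: 4 (2R,5S)-2-methyl-5-(prop-1-en-2-yl)-2-[(triethylsilyl)oxy]cyclohexan-1-one
Conditions: Et3SiOTf, 2,6-lutidine, CH2Cl2, −78 → 0 °C
Reagents that add atoms: triethylsilyl triflate CC[Si](CC)(CC)OS(=O)(=O)C(F)(F)F
Why: Silylation of a hindered tertiary alcohol with a silyl triflate, which touches no stereocentre; the TES cap blocks α-ketol shifts and later iodoetherification and raises the facial bias in step 4.

Step 3
Reactants: 4 (2R,5S)-2-methyl-5-(prop-1-en-2-yl)-2-[(triethylsilyl)oxy]cyclohexan-1-one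
Product: 6 (2R,5R)-6-diazo-2-methyl-5-(prop-1-en-2-yl)-2-[(triethylsilyl)oxy]cyclohexan-1-one, via trifluoroacetyl ketone 5 (not isolated)
Conditions: LiN(SiMe3)2, THF, −78 °C; CF3CO2CH2CF3; aq. HCl; then p-acetamidobenzenesulfonyl azide, Et3N, H2O (1 equiv), MeCN, 25 °C
Reagents that add atoms: p-acetamidobenzenesulfonyl azide CC(=O)Nc1ccc(cc1)S(=O)(=O)N=[N+]=[N-]; 2,2,2-trifluoroethyl trifluoroacetate FC(F)(F)COC(=O)C(F)(F)F (its CF3CO group stands in 5 only)
Why: Detrifluoroacetylative (Regitz-type) diazo transfer, in which the ketone can enolise only towards its CH2 side because the other α-carbon is quaternary, the enolate is C-trifluoroacetylated to 5, and this activated 1,3-dicarbonyl accepts N2 from the sulfonyl azide with loss of the trifluoroacetyl group.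

Step 4
Reactants: 6 (2R,5R)-6-diazo-2-methyl-5-(prop-1-en-2-yl)-2-[(triethylsilyl)oxy]cyclohexan-1-one
Product: 9 (3S,3aS,6R,6aS)-3-(iodomethyl)-3,6-dimethyl-6-[(triethylsilyl)oxy]hexahydro-1H-cyclopenta[c]furan-1-one, via ketene 7 (not isolated), via all-cis acid 8 (not isolated)
Conditions: hν (365 nm), THF/H2O, 0 °C; then NaHCO3, I2, 0 °C, dark
Reagents that add atoms: water O; iodine II
Why: Photolysis of the s-Z-locked cyclic α-diazoketone expels N2 with concerted 1,2-shift of the only carbon substituent on the carbonyl carbon, the silyloxy-bearing quaternary carbon, which moves with retention to the diazo carbon (photochemical Wolff rearrangement; the closest known type is ring contraction of 2-diazocyclohexanones), so the six-membered carvone ring becomes ring C and its carbonyl carbon is extruded as ketene 7. Water adds to 7, and the ene-diol should be protonated at the ring carbon from the face that carries CH3 and H, away from OTES and isopropenyl, which places CO2H cis to both (all-cis acid 8, a kinetic and contra-thermodynamic outcome). Bicarbonate and iodine then close the γ-lactone, which only the cis acid can do, so any trans acid stays behind as its salt and is removed. The new oxygenated quaternary carbon is set by the A1,3-preferred rotamer of the isopropenyl group (=CH2 eclipsing the ring-fusion H), which puts CH2I on the convex face and CH3 on the concave face of the cis-bicyclo[3.3.0] lactone. Modes of closure: ring C by 1,2-carbon shift (six to five atoms), and the lactone by 5-exo-trig attack of carboxylate oxygen on the iodonium ion. The step needs Wolff shift over 1,2-H shift or cyclopropanation (secured by the s-Z geometry and direct irradiation) and lactonisation over iodoetherification (secured by the TES cap on the tertiary alcohol).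

Step 5
Reactants: 9 (3S,3aS,6R,6aS)-3-(iodomethyl)-3,6-dimethyl-6-[(triethylsilyl)oxy]hexahydro-1H-cyclopenta[c]furan-1-one
Product: 10 (3S,3aS,6R,6aS)-3-(iodomethyl)-3,6-dimethyl-6-[(triethylsilyl)oxy]hexahydro-1H-cyclopenta[c]furan-1-ol (anomeric mixture)
Conditions: iBu2AlH (1.1 equiv), CH2Cl2, −78 °C; aq. KNaC4H4O6
Reagents that add atoms: none
Why: Partial reduction of a γ-lactone to the lactol at low temperature, where the tetrahedral aluminium alkoxide persists and the neopentyl-type C–I bond and the silyl ether are inert; the new hemiacetal carbon is an inconsequential anomeric mixture.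

Step 6
Reactants: 11 2-methylbenzene-1,3,5-triol (2-methylphloroglucinol)
Product: 12 2-methyl-5-[(triisopropylsilyl)oxy]benzene-1,3-diol
Conditions: iPr3SiCl (1.0 equiv), imidazole, DMF, 0 °C
Reagents that add atoms: triisopropylsilyl chloride CC(C)[Si](Cl)(C(C)C)C(C)C
Why: Sterically controlled monosilylation, in which the bulky chlorosilane should take the one phenol flanked by two C–H positions rather than the two phenols ortho to CH3, installing the helper group that later steers the spiro centre.

Step 7
Reactants: 10 lactol; 12 2-methyl-5-[(triisopropylsilyl)oxy]benzene-1,3-diol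
Product: 15 4-{[(1S,2R,5S)-5-[(2S)-2-hydroxy-1-iodopropan-2-yl]-2-methyl-2-(triethylsilyloxy)cyclopentyl]methyl}-2-methyl-5-(triisopropylsilyloxy)benzene-1,3-diol, via benzylic ether 13 (not isolated), via o-quinone methide 14 (not isolated)
Conditions: (PhO)2P(O)OH (10 mol %), 4 Å MS, CH2Cl2, 0 → 25 °C; then Hantzsch ester (1.3 equiv), 35 °C
Reagents that add atoms: none
Why: Brønsted-acid Friedel–Crafts alkylation of the aryl C-glycosidation type (reversible O-attack drains to C-attack) joins the cyclic oxocarbenium ion of 10 to one of the two equivalent free positions of 12; the same acid then ionises benzylic ether 13 to o-quinone methide 14, which the Hantzsch ester reduces by organocatalytic transfer hydrogenation, and the ring-fusion stereocentre stays locked in the cis-bicycle until the C–C bond exists.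

Step 8
Reactants: 15 iodohydrin arene
Product: 17 spiro dienone (ring B closed; C–OTIPS carbon of ring A cis to the ring B hydroxyl; TES ether retained), via epoxide 16 (not isolated)
Conditions: KOtBu (3.2 equiv), THF, 0 → 40 °C; aq. NH4Cl
Reagents that add atoms: none
Why: Williamson closure gives epoxide 16, and the resorcinolate carbon ortho and para to O− opens it at CH2 (anionic alkylative dearomatisation, 6-endo epoxide-opening cyclisation of a stabilised carbanion, forced because the other epoxide carbon is quaternary); backside attack demands a chair with the C–O bond equatorial and the carbinol CH3 axial, and the ring A flank bearing OTIPS should avoid the axial site syn to that CH3, which sets the spiro centre.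

Step 9
Reactants: 17 spiro dienone
Product: 18 spiro trione diol (both silyl groups removed, drawn as dienol-one)
Conditions: HF·pyridine, THF/pyridine, 0 → 25 °C
Reagents that add atoms: none
Why: Fluoride-driven Si–O cleavage removes the vinylogous silyl ester and the tertiary TES ether under buffered conditions that leave the tertiary alcohols and all stereocentres untouched.

Step 10
Reactants: 18 spiro trione diol; 19 (S)-2-methylbutanoic acid
Product: 21 2-acyl spiro compound (ring A carries the (S)-2-methylbutanoyl group on the carbon between two C–O carbons and CH3 on the other enolic carbon), via enol ester 20 (not isolated)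
Conditions: DCC, DMAP (1.2 equiv), CH2Cl2, 0 → 25 °C
Reagents that add atoms: none
Why: Steglich O-acylation followed by DMAP-mediated O-to-C acyl migration (Fries-type, standard for cyclic 1,3-diones) should end at the only C–H position between two carbonyl groups, where the product is a chelated enolised β-triketone, while the tertiary alcohols do not react and the α-stereocentre of the acid is retained under these mild conditions.

Step 11
Reactants: 21 2-acyl spiro compound
Product: 22 target
Conditions: Pd2(dba)3·CHCl3 (2.5 mol %), DACH-phenyl Trost ligand (7.5 mol %; enantiomer chosen for the new (R)-configured centre), prenyl methyl carbonate, CH2Cl2, 0 → 25 °C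
Reagents that add atoms: prenyl methyl carbonate COC(=O)OCC=C(C)C
Why: Tsuji–Trost asymmetric allylic alkylation, in which zerovalent palladium ionises the carbonate, the liberated methoxide deprotonates 21, and the only alkylable ring carbon (the one bearing CH3) attacks the unhindered CH2 terminus of the prenyl-palladium cation (reversible O-allylation drains to C-allylation), the chiral ligand pocket choosing the enolate face that gives the (R)-configured quaternary centre.

Compound list
1 | (S)-(+)-carvone | CC1=CC[C@@H](CC1=O)C(C)=C | starting material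
2 | (2R,5S)-2-hydroperoxy-2-methyl-5-(prop-1-en-2-yl)cyclohexan-1-one | CC(=C)[C@H]1CC[C@@](C)(OO)C(=O)C1 | intermediate
3 | (2R,5S)-2-hydroxy-2-methyl-5-(prop-1-en-2-yl)cyclohexan-1-one | CC(=C)[C@H]1CC[C@@](C)(O)C(=O)C1 | intermediate
4 | (2R,5S)-2-methyl-5-(prop-1-en-2-yl)-2-[(triethylsilyl)oxy]cyclohexan-1-one | CC(=C)[C@H]1CC[C@@](C)(O[Si](CC)(CC)CC)C(=O)C1 | intermediate
5 | 6-trifluoroacetyl derivative of 4 (keto/enol mixture, C6 unassigned) | CC(=C)[C@H]1CC[C@@](C)(O[Si](CC)(CC)CC)C(=O)C1C(=O)C(F)(F)F | intermediate
6 | (2R,5R)-6-diazo-2-methyl-5-(prop-1-en-2-yl)-2-[(triethylsilyl)oxy]cyclohexan-1-one | CC(=C)[C@H]1CC[C@@](C)(O[Si](CC)(CC)CC)C(=O)C1=[N+]=[N-] | intermediate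
7 | [(2R,5R)-2-methyl-5-(prop-1-en-2-yl)-2-(triethylsilyloxy)cyclopentylidene]methanone (ketene) | CC(=C)[C@H]1CC[C@@](C)(O[Si](CC)(CC)CC)C1=C=O | intermediate
8 | (1S,2R,5S)-2-methyl-5-(prop-1-en-2-yl)-2-[(triethylsilyl)oxy]cyclopentane-1-carboxylic acid (CO2H, OTES and isopropenyl all cis) | CC(=C)[C@H]1CC[C@@](C)(O[Si](CC)(CC)CC)[C@H]1C(=O)O | intermediate
9 | (3S,3aS,6R,6aS)-3-(iodomethyl)-3,6-dimethyl-6-[(triethylsilyl)oxy]hexahydro-1H-cyclopenta[c]furan-1-one | O=C1O[C@](C)(CI)[C@H]2CC[C@@](C)(O[Si](CC)(CC)CC)[C@@H]12 | intermediate
10 | lactol of 9 (C1 anomeric mixture) | OC1O[C@](C)(CI)[C@H]2CC[C@@](C)(O[Si](CC)(CC)CC)[C@@H]12 | intermediate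
11 | 2-methylbenzene-1,3,5-triol | Cc1c(O)cc(O)cc1O | starting material
12 | 2-methyl-5-[(triisopropylsilyl)oxy]benzene-1,3-diol | Cc1c(O)cc(O[Si](C(C)C)(C(C)C)C(C)C)cc1O | intermediate
13 | benzylic ether: lactol OH of 10 replaced by the 2,4-dihydroxy-3-methyl-6-(triisopropylsilyloxy)phenyl group, core stereocentres as in 10 | Cc1c(O)cc(O[Si](C(C)C)(C(C)C)C(C)C)c(C2O[C@](C)(CI)[C@H]3CC[C@@](C)(O[Si](CC)(CC)CC)[C@@H]23)c1O | intermediate
14 | o-quinone methide formed by ring opening of 13 | CC1=C(O)C=C(O[Si](C(C)C)(C(C)C)C(C)C)C(=C[C@H]2[C@H](CC[C@@]2(C)O[Si](CC)(CC)CC)[C@](C)(O)CI)C1=O | intermediate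
15 | 4-{[(1S,2R,5S)-5-[(2S)-2-hydroxy-1-iodopropan-2-yl]-2-methyl-2-(triethylsilyloxy)cyclopentyl]methyl}-2-methyl-5-(triisopropylsilyloxy)benzene-1,3-diol | Cc1c(O)cc(O[Si](C(C)C)(C(C)C)C(C)C)c(C[C@H]2[C@H](CC[C@@]2(C)O[Si](CC)(CC)CC)[C@](C)(O)CI)c1O | intermediate
16 | epoxide of 15, side chain (2S)-2-methyloxiran-2-yl | Cc1c(O)cc(O[Si](C(C)C)(C(C)C)C(C)C)c(C[C@H]2[C@H](CC[C@@]2(C)O[Si](CC)(CC)CC)[C@@]3(C)CO3)c1O | intermediate
17 | spiro dienone: rings A, B and C assembled, OTIPS enol ether on ring A, TES ether on ring C, spiro centre as in the target | CC1=C(O)[C@]2(C[C@H]3[C@H](CC[C@@]3(C)O[Si](CC)(CC)CC)[C@](C)(O)C2)C(O[Si](C(C)C)(C(C)C)C(C)C)=CC1=O | intermediate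
18 | spiro trione diol (17 without silyl groups) | CC1=C(O)[C@]2(C[C@H]3[C@H](CC[C@@]3(C)O)[C@](C)(O)C2)C(O)=CC1=O | intermediate
19 | (S)-2-methylbutanoic acid | CC[C@H](C)C(=O)O | starting material
20 | enol (S)-2-methylbutanoate of 18 | CC[C@H](C)C(=O)OC1=CC(=O)[C@@]2(C[C@H]3[C@H](CC[C@@]3(C)O)[C@](C)(O)C2)C(O)=C1C | intermediate
21 | C-acylated spiro compound (target lacking the prenyl group) | CC[C@H](C)C(=O)C1=C(O)C(C)=C(O)[C@]2(C[C@H]3[C@H](CC[C@@]3(C)O)[C@](C)(O)C2)C1=O | intermediate
22 | target | CC[C@H](C)C(=O)C1=C(O)[C@@](C)(CC=C(C)C)C(=O)[C@]2(C[C@H]3[C@H](CC[C@@]3(C)O)[C@](C)(O)C2)C1=O | target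

Total step count: 11. Longest linear sequence: 10 steps (steps 1–5 and 7–11).

Steps most likely to fail

1. Step 8. The 6-endo epoxide opening may be slower than O-centred or intermolecular attack, the aryl silyl ether may be lost under alkoxide, and the facial bias at the spiro carbon may be low. The fallback inverts the polarity of the closure and sets out from acid 8, isolated by extraction after the photolysis and before iodine is added. Reduction with LiAlH4 in Et2O gives the primary alcohol F1. Dess–Martin oxidation gives the aldehyde F2, which is used at once. Union with 12 under the conditions of step 7 gives the isopropenyl arene F3. Oxidative dearomatisation with PhI(OAc)2 in MeCN/H2O at 0 °C then makes the substituted arene carbon electrophilic. The CH2 terminus of the isopropenyl group attacks it (6-endo, Markovnikov), and water captures the tertiary cation anti to the new C–C bond, which should place OH equatorial as in the main route. This fallback comes back to the route at 17.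

2. Step 7. Friedel–Crafts attack next to the OTIPS group may be slow, and the ring-fusion configuration may be lost if the o-quinone methide tautomerises to a styrene before hydride transfer. The fallback uses a more acidic ring A partner and aminocatalysis; it sets out from 10, 11 and 19. Acylation of 11 with 19 in BF3·OEt2 gives (S)-1-(2,4,6-trihydroxy-3-methylphenyl)-2-methylbutan-1-one F4. Three-component reductive alkylation of F4 with 10 (L-proline, Hantzsch ester, CH2Cl2/EtOH) gives the acylated iodohydrin arene F5. K2CO3 in MeOH closes ring B to the acylated spiro TES ether F6. HF·pyridine then returns the sequence to the route at 21, so steps 6 and 10 fall away. The cost is that the spiro centre is then steered only by the chelated acyl flank.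

3. Step 11. Facial selectivity may be poor if ligand and substrate are mismatched, and O-allylation or attack at the tertiary terminus of the prenyl cation may compete. The fallback sets out from 21. It uses the smaller and better behaved allyl methyl carbonate with the same palladium/ligand system, which gives the allyl compound F7. Cross metathesis of F7 with 2-methylbut-2-ene (second-generation Grubbs catalyst, CH2Cl2, 40 °C) converts allyl into prenyl and comes back at 22.

Further compounds
F1 | step 8 | primary alcohol from 8 (CO2H reduced to CH2OH, stereocentres unchanged) | CC(=C)[C@H]1CC[C@@](C)(O[Si](CC)(CC)CC)[C@H]1CO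
F2 | step 8 | aldehyde from F1 (stereocentres unchanged) | CC(=C)[C@H]1CC[C@@](C)(O[Si](CC)(CC)CC)[C@H]1C=O
F3 | step 8 | isopropenyl arene (15 with isopropenyl in place of the iodohydrin side chain) | Cc1c(O)cc(O[Si](C(C)C)(C(C)C)C(C)C)c(C[C@H]2[C@H](CC[C@@]2(C)O[Si](CC)(CC)CC)C(C)=C)c1O
F4 | step 7 | (S)-1-(2,4,6-trihydroxy-3-methylphenyl)-2-methylbutan-1-one | CC[C@H](C)C(=O)c1c(O)cc(O)c(C)c1O
F5 | step 7 | acylated iodohydrin arene | CC[C@H](C)C(=O)c1c(O)c(C[C@H]2[C@H](CC[C@@]2(C)O[Si](CC)(CC)CC)[C@](C)(O)CI)c(O)c(C)c1O
F6 | step 7 | acylated spiro TES ether (21 with OTES on ring C) | CC[C@H](C)C(=O)C1=C(O)C(C)=C(O)[C@]2(C[C@H]3[C@H](CC[C@@]3(C)O[Si](CC)(CC)CC)[C@](C)(O)C2)C1=O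
F7 | step 11 | allyl compound (22 with allyl in place of prenyl) | CC[C@H](C)C(=O)C1=C(O)[C@@](C)(CC=C)C(=O)[C@]2(C[C@H]3[C@H](CC[C@@]3(C)O)[C@](C)(O)C2)C1=O
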